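Everything rests on cutting ring A at C1–C2 and C5–C6. The C2–C3–C4–C5 segment has the 1,3-dioxygenation of an acetoacetate, and C1 (CO2Me) and C6 (CH3) are the two alkyne carbons of methyl but-2-ynoate. One Diels–Alder/aromatization therefore closes ring A, makes both C–C bonds and releases the C2 phenol while the C4 oxygen already carries the ring B acyl group, so the two ring A oxygens never have to be told apart. The diene partner is a 1-methoxy-1-silyloxybuta-1,3-diene whose 3-oxygen is esterified by the hexasubstituted, dibenzyl-protected chloro acid of ring B. It derives from methyl acetoacetate by O-acylation and γ-deprotonation/silylation.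

Key step: step 6

Numbering: ring A has C1 (CO2Me), C2 (OH), C4 (O-acyl) and C6 (CH3). Ring B has C1' (C=O), C2' (O), C3' (CH3), C4' (O), C5' (Cl) and C6' (CH3).
Remark on protection: the ring B phenols travel as benzyl ethers. These tolerate acid chloride formation (an ortho acetal-type ether could cyclise onto the acyl chloride), LDA, 130 °C and the acidic work-up of the key step. They leave by neutral hydrogenolysis, which spares the depside ester.
Assumption: the target is achiral. The ketene acetal geometry of 9 and the racemic ketal carbon of 11 vanish on aromatization and need no control.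

Step 1
Reactants: 1 methyl 2,4-dihydroxy-3,6-dimethylbenzoate
Product: 2 methyl 5-chloro-2,4-dihydroxy-3,6-dimethylbenzoate
Conditions: SO2Cl2 (1.05 equiv), Et2O, 0 °C to rt
Reagents that add atoms: sulfuryl chloride, O=S(=O)(Cl)Cl
Why: Electrophilic aromatic chlorination can only occur at C5', the single free ring position, which is ortho to the 4'-OH and para to the 2'-OH, and one equivalent of reagent avoids dearomatising over-chlorination.

Step 2
Reactants: 2 methyl 5-chloro-2,4-dihydroxy-3,6-dimethylbenzoate
Product: 3 methyl 2,4-bis(benzyloxy)-5-chloro-3,6-dimethylbenzoate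
Conditions: BnBr (2.6 equiv), K2CO3 (3 equiv), DMF, 70 °C
Reagents that add atoms: benzyl bromide, BrCc1ccccc1
Why: In this Williamson ether synthesis both phenoxides, including the hydrogen-bonded and flanked C2' one, are alkylated by the reactive benzylic bromide in DMF, while the ester and the aryl chloride are untouched.

Step 3
Reactants: 3 methyl 2,4-bis(benzyloxy)-5-chloro-3,6-dimethylbenzoate
Product: 4 2,4-bis(benzyloxy)-5-chloro-3,6-dimethylbenzoic acid
Conditions: KOH (10 equiv), DMSO–H2O (4:1), 100 °C; then 2 M HCl, 0 °C
Reagents that add atoms: potassium hydroxide, [K+].[OH-]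
Why: Saponification of a di-ortho-substituted benzoate needs poorly solvated hydroxide at high temperature, conditions under which benzyl ethers and the electron-rich aryl chloride are inert and the protected acid does not decarboxylate.

Step 4
Reactants: 4 2,4-bis(benzyloxy)-5-chloro-3,6-dimethylbenzoic acid; 5 methyl acetoacetate
Product: 7 methyl (E)-3-{[2,4-bis(benzyloxy)-5-chloro-3,6-dimethylbenzoyl]oxy}but-2-enoate, via acid chloride 6 (not isolated)
Conditions: (COCl)2 (1.5 equiv), DMF (cat.), CH2Cl2, 0 °C to rt, evaporate; then 5 (2 equiv), Et3N (3 equiv), DMPU, 0 °C to rt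
Reagents that add atoms: oxalyl chloride, O=C(Cl)C(=O)Cl (supplies only the chlorine of intermediate 6)
Why: After DMF-catalysed acid chloride formation, this enolate O-acylation pairs a non-chelated ammonium enolate in a dipolar aprotic medium with a hard, acylium-like di-ortho-substituted aroyl chloride, so it should react at oxygen and give mainly the E enol ester (CH3 cis to CO2Me), and the shielded carbonyl blocks later O-to-C acyl transfer.

Step 5
Reactants: 7 methyl (E)-3-{[2,4-bis(benzyloxy)-5-chloro-3,6-dimethylbenzoyl]oxy}but-2-enoate
Product: 9 (3Z)-4-methoxy-4-(trimethylsilyloxy)buta-1,3-dien-2-yl 2,4-bis(benzyloxy)-5-chloro-3,6-dimethylbenzoate, via lithium dienolate 8 (not isolated)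
Conditions: Me3SiCl (2 equiv) present from the start, LDA (1.15 equiv) added last, THF, −78 °C; evaporate, pentane–toluene, filter under Ar; used crude
Reagents that add atoms: chlorotrimethylsilane, C[Si](C)(C)Cl; lithium diisopropylamide, [Li+].CC(C)[N-]C(C)C (supplies only the lithium of intermediate 8)
Why: Kinetic γ-deprotonation and O-silylation of a β-oxygenated crotonate is the standard entry to vinylketene silyl acetals; here the cis ester carbonyl directs the base to the methyl group, Me3SiCl already present traps dienolate 8 before it can expel the carboxylate, and the shielded aroyl carbonyl and the less acidic C6' methyl are left alone.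

Step 6
Reactants: 9 (3Z)-4-methoxy-4-(trimethylsilyloxy)buta-1,3-dien-2-yl 2,4-bis(benzyloxy)-5-chloro-3,6-dimethylbenzoate; 10 methyl but-2-ynoate
Product: 13 methyl 4-{[2,4-bis(benzyloxy)-5-chloro-3,6-dimethylbenzoyl]oxy}-2-hydroxy-6-methylbenzoate, via cyclohexadiene ketal 11 (not isolated), via aryl silyl ether 12 (not isolated)
Conditions: 10 (8 equiv, neat), BHT (cat.), sealed tube, 130 °C; evaporate excess 10; then 1 M HCl–THF, rt
Reagents that add atoms: none
Why: The two oxygens on the ketene acetal carbon and the acyloxy group two carbons away raise the HOMO of 9 and put its largest coefficient on the CH2 terminus, so a normal-electron-demand, concerted but asynchronous (4+2) cycloaddition to the electron-poor triple bond of 10 gives the 1,4-cyclohexadiene 11. The closest known reaction type is the Diels–Alder/aromatization of 1,1,3-trioxygenated butadienes (vinylketene acetals) with acetylenic esters, which builds resorcylates in the same way. Ring A closes as a six-membered carbocycle in an intermolecular (4+2) mode, with C5–C6 bond formation running ahead of C1–C2. No stereocentre survives: the ketal carbon of 11 is racemic and is flattened when acid protonates the more basic methoxy oxygen, methanol leaves and the doubly allylic C5 proton is lost to give 12, whose Si–O bond hydrolyses on work-up to the hydrogen-bonded phenol 13. The selectivity needed is regiochemical, and it is secured by matched polarisation (nucleophilic CH2 to the methyl-bearing β-carbon of 10), which puts CH3 on C6 and CO2Me on C1 next to the new C2 oxygen. The di-ortho-substituted aroyl group is too shielded to migrate at 130 °C, and the benzyl ethers and the aryl chloride are inert to heat and to the dilute acid.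

Step 7
Reactants: 13 methyl 4-{[2,4-bis(benzyloxy)-5-chloro-3,6-dimethylbenzoyl]oxy}-2-hydroxy-6-methylbenzoate
Product: 14 methyl 4-[(5-chloro-2,4-dihydroxy-3,6-dimethylbenzoyl)oxy]-2-hydroxy-6-methylbenzoate (CNP0171762.0)
Conditions: H2 (1 atm), 10% Pd/C, EtOAc, rt, stopped after uptake of two equivalents
Reagents that add atoms: none
Why: Catalytic hydrogenolysis of aryl benzyl ethers is fast on Pd/C in neutral EtOAc, whereas the electron-rich, doubly flanked C5'–Cl bond is reduced only slowly without added base, and both esters are inert.

Compound list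
1 | methyl 2,4-dihydroxy-3,6-dimethylbenzoate | COC(=O)c1c(C)cc(O)c(C)c1O | starting material
2 | methyl 5-chloro-2,4-dihydroxy-3,6-dimethylbenzoate | COC(=O)c1c(C)c(Cl)c(O)c(C)c1O | intermediate
3 | methyl 2,4-bis(benzyloxy)-5-chloro-3,6-dimethylbenzoate | COC(=O)c1c(C)c(Cl)c(OCc2ccccc2)c(C)c1OCc3ccccc3 | intermediate
4 | 2,4-bis(benzyloxy)-5-chloro-3,6-dimethylbenzoic acid | OC(=O)c1c(C)c(Cl)c(OCc2ccccc2)c(C)c1OCc3ccccc3 | intermediate
5 | methyl acetoacetate | COC(=O)CC(C)=O | starting material
6 | 2,4-bis(benzyloxy)-5-chloro-3,6-dimethylbenzoyl chloride (not isolated) | ClC(=O)c1c(C)c(Cl)c(OCc2ccccc2)c(C)c1OCc3ccccc3 | intermediate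
7 | methyl (E)-3-{[2,4-bis(benzyloxy)-5-chloro-3,6-dimethylbenzoyl]oxy}but-2-enoate | COC(=O)/C=C(\C)OC(=O)c1c(C)c(Cl)c(OCc2ccccc2)c(C)c1OCc3ccccc3 | intermediate
8 | lithium dienolate of 7, O–Li cis to the diene chain (not isolated) | C=C(OC(=O)c1c(C)c(Cl)c(OCc2ccccc2)c(C)c1OCc3ccccc3)/C=C(/OC)[O-].[Li+] | intermediate
9 | (3Z)-4-methoxy-4-(trimethylsilyloxy)buta-1,3-dien-2-yl 2,4-bis(benzyloxy)-5-chloro-3,6-dimethylbenzoate | C=C(OC(=O)c1c(C)c(Cl)c(OCc2ccccc2)c(C)c1OCc3ccccc3)/C=C(/OC)O[Si](C)(C)C | intermediate
10 | methyl but-2-ynoate | CC#CC(=O)OC | starting material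
11 | methyl 4-{[2,4-bis(benzyloxy)-5-chloro-3,6-dimethylbenzoyl]oxy}-6-methoxy-2-methyl-6-(trimethylsilyloxy)cyclohexa-1,4-diene-1-carboxylate, racemic (not isolated) | COC(=O)C1=C(C)CC(OC(=O)c2c(C)c(Cl)c(OCc3ccccc3)c(C)c2OCc4ccccc4)=CC1(OC)O[Si](C)(C)C | intermediate
12 | methyl 4-{[2,4-bis(benzyloxy)-5-chloro-3,6-dimethylbenzoyl]oxy}-2-methyl-6-(trimethylsilyloxy)benzoate (not isolated) | COC(=O)c1c(C)cc(OC(=O)c2c(C)c(Cl)c(OCc3ccccc3)c(C)c2OCc4ccccc4)cc1O[Si](C)(C)C | intermediate
13 | methyl 4-{[2,4-bis(benzyloxy)-5-chloro-3,6-dimethylbenzoyl]oxy}-2-hydroxy-6-methylbenzoate | COC(=O)c1c(C)cc(OC(=O)c2c(C)c(Cl)c(OCc3ccccc3)c(C)c2OCc4ccccc4)cc1O | intermediate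
14 | methyl 4-[(5-chloro-2,4-dihydroxy-3,6-dimethylbenzoyl)oxy]-2-hydroxy-6-methylbenzoate | COC(=O)c1c(C)cc(OC(=O)c2c(C)c(Cl)c(O)c(C)c2O)cc1O | target

Total step count: 7. Longest linear sequence: 7 steps (1 to 14); 5 and 10 enter as purchased materials.

Steps most likely to fail

1. Step 6.
- The acyloxy group is a weaker donor than a silyloxy group, and an internal alkynoate is a modest dienophile, so the cycloaddition may be slow.
- Thermal oxygen-to-carbon silyl migration, fragmentation of the ketene acetal with transfer of silicon to the carboxylate, or adventitious hydrolysis may then outrun it.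
- Expulsion of silanol instead of methanol during aromatization would erode the free C2 phenol.
- Diene that does not react should revert to 7 on work-up and can be recycled.
- Fallback, setting out from 10 and 4: 10 is heated with commercial 1-methoxy-1,3-bis(trimethylsilyloxy)buta-1,3-diene, the fully silylated and more electron-rich relative of 9. Acidic work-up gives methyl 2,4-dihydroxy-6-methylbenzoate F1.
- Acid 4 is then joined to the unchelated 4-OH of F1 with trifluoroacetic anhydride in toluene. This is the classical depside esterification through the mixed anhydride, and the hydrogen-bonded 2-OH stays free. It comes back to the route at 13.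

2. Step 5.
- The dienolate may collapse by expulsion of the carboxylate (E1cB-type loss towards an allenic ester) before it is silylated.
- Deprotonation may stray to the C6' benzylic methyl group.
- The ketene acetal may hydrolyse during the non-aqueous isolation.
- Fallback, setting out from acid chloride 6: the acyl group is put on last, so that no enol ester ever meets a strong base.
- AlCl3-mediated Friedel–Crafts-type acylation of 1,1-dichloroethene with acetyl chloride gives 4,4-dichlorobut-3-en-2-one F2. NaOMe in MeOH converts it into 4,4-dimethoxybut-3-en-2-one F3.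
- F3 is deprotonated at the methyl ketone with KHMDS (THF, −78 °C) and O-acylated in the same flask by 6. This gives 4,4-dimethoxybuta-1,3-dien-2-yl 2,4-bis(benzyloxy)-5-chloro-3,6-dimethylbenzoate F4, a silicon-free ketene acetal that tolerates handling.
- Heating F4 with 10, followed by loss of methanol, gives methyl 4-{[2,4-bis(benzyloxy)-5-chloro-3,6-dimethylbenzoyl]oxy}-2-methoxy-6-methylbenzoate F5.
- BCl3 with pentamethylbenzene in CH2Cl2 (−78 to 0 °C) removes the chelated 2-O-methyl group and both benzyl ethers in one operation, rejoining the route at 14.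

3. Step 4.
- Acylation may drift to carbon.
- The chelation-type Z geometry, which is less suited to γ-deprotonation, may form.
- The hindered acid chloride may simply react too slowly with a weakly populated enolate.
- Fallback, setting out from acid 4: cyanuric fluoride and pyridine in CH2Cl2 give 2,4-bis(benzyloxy)-5-chloro-3,6-dimethylbenzoyl fluoride F6, a small, hard and isolable acyl donor.
- F6 is combined with commercial methyl 3-(trimethylsilyloxy)but-2-enoate and catalytic tetrabutylammonium difluorotriphenylsilicate in THF. Fluoride-catalysed silyl–acyl exchange on the enol oxygen, driven by Si–F bond formation and running through a metal-free enolate, gives the enol ester and returns to the route at 7.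

Further compounds
F1 | step 6 | methyl 2,4-dihydroxy-6-methylbenzoate | COC(=O)c1c(C)cc(O)cc1O
F2 | step 5 | 4,4-dichlorobut-3-en-2-one | CC(=O)C=C(Cl)Cl
F3 | step 5 | 4,4-dimethoxybut-3-en-2-one | CC(=O)C=C(OC)OC
F4 | step 5 | 4,4-dimethoxybuta-1,3-dien-2-yl 2,4-bis(benzyloxy)-5-chloro-3,6-dimethylbenzoate | C=C(OC(=O)c1c(C)c(Cl)c(OCc2ccccc2)c(C)c1OCc3ccccc3)C=C(OC)OC
F5 | step 5 | methyl 4-{[2,4-bis(benzyloxy)-5-chloro-3,6-dimethylbenzoyl]oxy}-2-methoxy-6-methylbenzoate | COC(=O)c1c(C)cc(OC(=O)c2c(C)c(Cl)c(OCc3ccccc3)c(C)c2OCc4ccccc4)cc1OC
F6 | step 4 | 2,4-bis(benzyloxy)-5-chloro-3,6-dimethylbenzoyl fluoride | FC(=O)c1c(C)c(Cl)c(OCc2ccccc2)c(C)c1OCc3ccccc3
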